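**Remark on the chemistry:** atom labels follow flavone numbering for rings A and C and primed numbers for the piperidine (ring D). The only stereocentre, C2', is R in the target (N1' > aryl carbon > C3' > H) and keeps this descriptor in every intermediate, because the aryl carbon always outranks C3'.

## Structural features

The target is a 5,7-dihydroxyflavone: benzo ring A (C4a to C8a) fused to pyranone ring C, with an unsubstituted phenyl group (ring B) on C2. C8 of ring A carries a 1-methylpiperidine (ring D) through its C2', so the C8–C2' bond joins a fully oxygenated, phloroglucinol-type arene to a carbon that is both benzylic and α to nitrogen. C2' (R) is the only stereocentre; it has no stereogenic neighbour, so it must be set in the absolute sense and nothing in the molecule can relay or repair it. The fragile element is the C2'–N1' bond: the oxygen substituents ortho and para to C8 stabilise a benzylic cation or an ortho-quinone methide, so acid and heat can open ring D reversibly and erase the configuration, while the pyranone does not tolerate hydride or hard nucleophiles and the two phenols (5-OH chelated to the C4 carbonyl, 7-OH not) must stay masked until the end. The real difficulty is therefore twofold: absolute control at C2' and its survival through the Lewis-acidic steps that build ring C, and regiochemistry on ring A, where O1 has to be the oxygen next to C8 and not the one para to it. Ring D carries nothing except the N-methyl group and the aryl substituent, so C6' is a plain methylene between N1' and C5'; the key step uses exactly this, bringing C6' in as carbon monoxide between a terminal alkene carbon (C5') and a carbamate nitrogen. The same carbamate supplies the N-methyl group through its carbonyl carbon, so no nitrogen protecting group has to be taken off.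

## Logic of the disconnections

**21 to 20.** The two O–CH3 bonds at O5 and O7 are restored. Free phenols would interfere with the enolate acylation that builds ring C, and methyl ethers are the one ether type that survives hydride, BF3 and strong amide base. The skeleton does not change, but the end game shrinks to a single deprotection. The forward step must cleave both ethers, including the crowded one at O7, without ionising C2'–N1'.

**20 to 17 and 18.** O1–C2 and C2–C3 are cut, which removes ring C and ring B together. C3 is the methyl carbon of an aryl methyl ketone and C2 is an aroyl carbon, so 18 delivers seven carbons in one operation through the unisolated 19. The forward step must acylate at carbon and must close onto the single free hydroxyl of 17, under acid mild enough for C2'.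

**17 to 14 and 15.** The C4a–C4 bond is cut and the methyl ether on the C8a oxygen is restored. The aryl ring of 14 has a local mirror plane through C8 and C5, so its two free CH positions are equivalent and acylation can give only one ketone (16). The remaining demand is that the ether cleaved afterwards is the one between the acetyl group and C8.

**14 to 13 to 12.** No skeletal bond is cut: N–CH3 is traced back to N–CO2CH3 and the C5'–C6' single bond to the ene-carbamate double bond. The carbamate that the key step needs is thus converted, not removed. The hydride reduction must come before any carbonyl of ring C exists, and the hydrogenation must leave the benzylic C–N bond alone.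

**12 to 8 and 9.** N1'–C6' and C5'–C6' are cut, so C6' becomes 9 and ring D disappears. The stereocentre then sits in an acyclic homoallylic carbamate that imine allylation can reach. The forward step must hydroformylate at the terminal carbon only, must not migrate the alkene toward C2', and must close the ring through the carbamate N–H.

**8 to 5 and 6.** The N–C(O) bond is cut and the N–S bond restored (through 7). The sulfinyl group is the element that controls C2', whereas the methyl carbamate is what steps 3 and 5 need. The exchange requires acid, which has to be brief and cold because of the donor-rich benzylic position.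

**5 to 1, 2 and 3.** C2'–C3' and the C2'–N double bond of 4 are cut. C2' is an aldehyde carbon, 3 supplies C3' to C5', and 2 supplies nitrogen and the chiral information; all three are commercial. The forward step must add allyl to the Re face of 4.

## Other disconnections considered

**Alternative 1:** The cut is the C2=C3 bond of ring C. In the forward sense the keto-stabilised ylide A1 (benzoate on the C8a oxygen, phosphorane on the acetyl carbon) is heated in toluene; the ylide carbon adds to the ester carbonyl and collapse of the oxaphosphetane gives the N-Boc flavone A2.
- In its favour: the closure is neutral, passes through no enolisable diketone and needs no acid. On mildness toward C2' this is better than step 7 of the chosen plan.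
- Equal: the position of O1 is fixed by where the benzoate sits, but the same hydroxyl must first be freed selectively, exactly as in 17.
- Against: an ester carbonyl is a poor Wittig acceptor and here it is flanked by the piperidine, so prolonged heating is needed. A1 requires α-halogenation of an electron-rich aryl methyl ketone (ring halogenation competes), phosphonium salt formation, ylide generation and O-benzoylation of a hindered phenol, about four operations where the chosen plan uses one. The Boc group of A2 cannot be reduced to N-methyl once the pyranone exists, so acidic removal at a donor-flanked benzylic C–N bond and a separate N-methylation must follow. The disconnection also says nothing about ring D or C2', so an asymmetric piperidine synthesis such as step 3 is needed anyway.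
- Overall: mechanistically sound and gentler in the ring-closing event, but about five steps longer, with a carbamate that is removed and not converted.

**Alternative 2:** The cut removes the whole of ring A (C8–C8a, C6–C7 and the C4a–C8a closure). D-pipecolic acid A3 is homologated to the siloxyalkyne A4, which is heated with 3-ethoxycyclobutenone A5: four-electron ring opening to a vinylketene, [2+2] cycloaddition with the electron-rich alkyne, a second ring opening and six-electron electrocyclisation give the phenol A6.
- In its favour: C2' comes from the chiral pool, so no asymmetric step is needed; this is equal or better on the source of chirality. The three oxygens of ring A emerge fully differentiated (free hydroxyl on C8a, silyl ether on C7, ethyl ether on C5), so the place of O1 is settled from the outset. That is better than the chosen plan, which relies on a selective demethylation in step 6. No metal catalyst or pressurised gas is required.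
- Equal: the Boc group of A6 can still be reduced to N-methyl at the phenol stage, and ring C construction and the final ether cleavage are of the same kind.
- Against: making A4 means an ester-to-ynolate homologation with strong base next to the α-amino stereocentre, a real risk to C2', followed by silylation. A5 has to be prepared and is thermally sensitive. The cascade needs heat with a hindered alkyne. A6 still needs C4a acylation in competition with C6.
- Overall: an elegant pericyclic solution that is stronger on regiochemistry, comparable or slightly longer in step count (about ten from A3), and carries its main risk in the integrity of C2' during alkyne synthesis.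

**Alternative 3:** The cut is O1–C8a. The 2-fluoroaryl 1,3-diketone A7 is treated with K2CO3; the enolate oxygen adds to C8a and fluoride leaves from the Meisenheimer-type adduct, closing ring C to A8, which is the same compound as 20.
- In its favour: fluorine marks C8a, so no selective demethylation is needed and the O1–C8a regiochemistry is certain, which is better than the chosen plan. The closure is basic, not acidic, which is also better for C2'. Both methoxy groups are meta to fluorine and the ortho carbonyl activates, so the substitution is reasonable.
- Equal: the end game from A8 is identical, and the ring D chemistry of step 3 would work equally well on a fluoro-dimethoxyphenyl carbamate.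
- Against: the fluorinated ring loses the local symmetry that makes the two CH positions of 14 equivalent. The acyl group must enter specifically between fluorine and methoxy, whereas electrophilic acylation would prefer the position between the two methoxy groups, so a directed metalation and a separate diketone assembly are needed. The substitution on a dialkoxy arene needs heating in a dipolar solvent.
- Overall: equal in length or one to two steps longer; it trades one regiochemical question (which ether is cleaved) for another (where the acyl group enters).

Key step: step 3

## Route

**Step 1**
Reactants: 1 2,4,6-trimethoxybenzaldehyde; 2 (S)-2-methylpropane-2-sulfinamide; 3 allyl bromide (3-bromoprop-1-ene)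
Product: 5 (S)-2-methyl-N-[(1R)-1-(2,4,6-trimethoxyphenyl)but-3-en-1-yl]propane-2-sulfinamide, via N-sulfinyl imine 4 (not isolated)
Conditions: Ti(OEt)4 (2 equiv), THF, 60 °C; then indium powder (1.3 equiv), 3 (1.5 equiv), 60 °C; brine, filtration through Celite
Reagents that add atoms: none
Why: Ti(OEt)4-mediated condensation gives the E-configured N-sulfinyl imine 4, and the allylindium species formed in situ from 3 adds in a Barbier-type allylation through a chair-like transition state in which trivalent indium is bound to the imine nitrogen and the sulfinyl oxygen. With (S)-configured sulfur the tert-butyl group covers the Si face of the imine carbon, so allyl is delivered to the Re face and C2' is set as R (N > aryl > allyl > H) under control of the sulfur auxiliary. The diastereomers of 5 differ in physical properties, so a minor isomer should be removable by chromatography or crystallisation before the auxiliary is cleaved.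

**Step 2**
Reactants: 5 (S)-2-methyl-N-[(1R)-1-(2,4,6-trimethoxyphenyl)but-3-en-1-yl]propane-2-sulfinamide; 6 methyl chloroformate
Product: 8 methyl N-[(1R)-1-(2,4,6-trimethoxyphenyl)but-3-en-1-yl]carbamate, via amine hydrochloride 7 (not isolated)
Conditions: HCl (4 M in dioxane, 2 equiv), MeOH, 0 °C, 30 min, concentrate cold; then 6, NaHCO3, EtOAc/H2O, 0 °C to rt
Reagents that add atoms: none
Why: Acid methanolysis cleaves the N–S bond (the sulfinyl group leaves as its methyl ester) and the ammonium salt 7 is acylated under Schotten–Baumann conditions; C2' takes no part. Acid exposure is kept short, cold and near-stoichiometric because the benzylic C–N bond carries two ortho and one para methoxy donor and could ionise on prolonged treatment. The methyl carbamate is chosen because its N–H closes ring D in step 3 and its carbonyl carbon becomes the N-methyl group in step 5.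

**Step 3**
Reactants: 8 methyl N-[(1R)-1-(2,4,6-trimethoxyphenyl)but-3-en-1-yl]carbamate; 9 carbon monoxide
Product: 12 methyl (2R)-2-(2,4,6-trimethoxyphenyl)-3,4-dihydro-2H-pyridine-1-carboxylate, via linear aldehyde 10 (not isolated), via cyclic hemiaminal 11 (not isolated)
Conditions: Rh(acac)(CO)2 (1 mol%), BIPHEPHOS (3 mol%), CO/H2 (1:1, 5 bar), toluene (0.05 M), 70 °C
Reagents that add atoms: none
Why: This is rhodium-catalysed cyclohydrocarbonylation, a known reaction of N-acyl homoallylic amines: the monovalent rhodium hydride formed from Rh(acac)(CO)2, the bulky bisphosphite and syngas adds across the terminal alkene so that rhodium sits on the terminal carbon C5', 9 inserts to give the acyl complex, and hydrogenolysis releases the linear aldehyde 10 whose carbonyl carbon is C6'. The wide bite angle of the bisphosphite places both phosphorus atoms equatorial in the trigonal-bipyramidal hydride and its bulk disfavours the branched alkyl, which secures the C5'–C6' bond; the branched aldehyde would end as a methyl-substituted five-membered ring. The carbamate N–H then adds to the aldehyde carbonyl in a 6-exo-trig closure (N1'–C6') to give hemiaminal 11, and loss of water gives the N-acyl enamine 12, which takes the aldehyde out of reach of further hydroformylation, aldol or reduction chemistry. No stereocentre is created: the hemiaminal carbon is transient and ends sp2, and C2', two carbons from the alkene, is not involved as long as double-bond migration toward C2' stays slower than hydroformylation, which the fast linear-selective catalyst and the moderate temperature are chosen to ensure. No Brønsted acid is added, because an N-acyliminium ion could be trapped by the very nucleophilic ring CH positions of a second molecule; dehydration of 11 is left to the thermal conditions and the reaction is run dilute. A carbamate is used in place of a free or sulfinyl amine so that nitrogen neither binds rhodium nor forms a basic enamine.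

**Step 4**
Reactants: 12 methyl (2R)-2-(2,4,6-trimethoxyphenyl)-3,4-dihydro-2H-pyridine-1-carboxylate
Product: 13 methyl (2R)-2-(2,4,6-trimethoxyphenyl)piperidine-1-carboxylate
Conditions: H2 (1 atm), 10% Pd/C, EtOAc, rt
Reagents that add atoms: none
Why: Heterogeneous catalytic hydrogenation of the electron-rich ene-carbamate C5'=C6' bond. The carbamate nitrogen is a poor leaving group and the benzylic carbon is shielded by two ortho methoxy groups, so C2'–N hydrogenolysis should not compete, and C2' is untouched.

**Step 5**
Reactants: 13 methyl (2R)-2-(2,4,6-trimethoxyphenyl)piperidine-1-carboxylate
Product: 14 (2R)-1-methyl-2-(2,4,6-trimethoxyphenyl)piperidine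
Conditions: LiAlH4 (4 equiv), THF, reflux; H2O, 15% aq. NaOH, H2O at 0 °C
Reagents that add atoms: none
Why: LiAlH4 reduction of a carbamate to an N-methyl amine (hydride addition, loss of methoxide, reduction through the iminium ion). It is placed here because no ketone or pyranone is present yet, and the basic conditions do not endanger the benzylic C–N bond.

**Step 6**
Reactants: 14 (2R)-1-methyl-2-(2,4,6-trimethoxyphenyl)piperidine; 15 acetic anhydride
Product: 17 1-[2-hydroxy-4,6-dimethoxy-3-[(2R)-1-methylpiperidin-2-yl]phenyl]ethan-1-one, via trimethoxy ketone 16 (not isolated)
Conditions: BF3·OEt2 (6 equiv), CH2Cl2, 0 °C, 15 min; then 15 (3 equiv), 0 °C to rt; aq. Na2CO3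
Reagents that add atoms: none
Why: BF3 is added first so that the amine is held as its Lewis acid adduct, which blocks N-acylation and the C–N cleavage an N-acylammonium ion would invite; Friedel–Crafts acetylation then occurs at one of the two ring CH positions, equivalent by the local mirror plane of the aryl group, to give 16. Boron then chelates the new carbonyl and an ortho methoxy oxygen and the methyl group is lost to acetate; of the two ortho ethers, the one wedged between the acetyl group and C8 is twisted out of conjugation, more Lewis basic and relieved of strain on cleavage, so the hydroxyl should be freed next to the piperidine, as is known for 3-substituted 2,4,6-trimethoxyacetophenones including aryl piperidines. The boron chelate is hydrolysed on basic work-up.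

**Step 7**
Reactants: 17 1-[2-hydroxy-4,6-dimethoxy-3-[(2R)-1-methylpiperidin-2-yl]phenyl]ethan-1-one; 18 benzoyl chloride
Product: 20 5,7-dimethoxy-8-[(2R)-1-methylpiperidin-2-yl]-2-phenyl-4H-chromen-4-one, via 1,3-diketone 19 (not isolated)
Conditions: LiN(SiMe3)2 (4 equiv), THF, −78 to −10 °C; 18 (1.1 equiv), −78 °C to rt; then AcOH, conc. HCl, 50 °C; aq. NaHCO3
Reagents that add atoms: none
Why: Excess LiN(SiMe3)2 forms the phenoxide–enolate dianion, whose methyl ketone carbon is benzoylated by 18 (Claisen-type C-acylation, the one-flask form of the Baker–Venkataraman diketone synthesis; any O-benzoate formed would be carried to the same diketone by acyl migration under the excess base). Acid then cyclodehydrates 19: the only free hydroxyl adds to the benzoyl carbonyl and water is lost, which fixes O1 on C8a. Telescoping avoids isolating the amphoteric diketone, and the temperature is held at 50 °C to spare the benzylic C–N bond.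

**Step 8**
Reactants: 20 5,7-dimethoxy-8-[(2R)-1-methylpiperidin-2-yl]-2-phenyl-4H-chromen-4-one
Product: 21 5,7-dihydroxy-8-[(2R)-1-methylpiperidin-2-yl]-2-phenyl-4H-chromen-4-one
Conditions: BBr3 (8 equiv), CH2Cl2, −78 °C to rt; ice, aq. NaHCO3
Reagents that add atoms: none
Why: Boron tribromide cleaves aryl methyl ethers by O–B coordination and bromide attack on methyl; the 5-ether is assisted by chelation to the C4 carbonyl and the 7-ether needs the excess reagent and room temperature. The amine and the carbonyl each bind one equivalent and are released on aqueous work-up. The reaction is kept at or below room temperature so that the C2'–N bond, which could open to an ortho-quinone methide once the 7-hydroxyl is free, does not ionise.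

## Compound list

1 | 2,4,6-trimethoxybenzaldehyde | COc1cc(OC)c(C=O)c(OC)c1 | starting material
2 | (S)-2-methylpropane-2-sulfinamide | CC(C)(C)[S@](=O)N | starting material
3 | allyl bromide (3-bromoprop-1-ene) | C=CCBr | starting material
4 | (S)-2-methyl-N-[(E)-(2,4,6-trimethoxyphenyl)methylidene]propane-2-sulfinamide | CC(C)(C)[S@](=O)/N=C/c1c(OC)cc(OC)cc1OC | intermediate
5 | (S)-2-methyl-N-[(1R)-1-(2,4,6-trimethoxyphenyl)but-3-en-1-yl]propane-2-sulfinamide | CC(C)(C)[S@](=O)N[C@H](CC=C)c1c(OC)cc(OC)cc1OC | intermediate
6 | methyl chloroformate | COC(=O)Cl | starting material
7 | (1R)-1-(2,4,6-trimethoxyphenyl)but-3-en-1-amine hydrochloride | C=CC[C@@H](N)c1c(OC)cc(OC)cc1OC.Cl | intermediate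
8 | methyl N-[(1R)-1-(2,4,6-trimethoxyphenyl)but-3-en-1-yl]carbamate | C=CC[C@@H](NC(=O)OC)c1c(OC)cc(OC)cc1OC | intermediate
9 | carbon monoxide | [C-]#[O+] | starting material
10 | methyl N-[(1R)-5-oxo-1-(2,4,6-trimethoxyphenyl)pentyl]carbamate | O=CCCC[C@@H](NC(=O)OC)c1c(OC)cc(OC)cc1OC | intermediate
11 | methyl (2R)-6-hydroxy-2-(2,4,6-trimethoxyphenyl)piperidine-1-carboxylate (both C6 epimers) | COC(=O)N1C(O)CCC[C@@H]1c1c(OC)cc(OC)cc1OC | intermediate
12 | methyl (2R)-2-(2,4,6-trimethoxyphenyl)-3,4-dihydro-2H-pyridine-1-carboxylate | COC(=O)N1C=CCC[C@@H]1c1c(OC)cc(OC)cc1OC | intermediate
13 | methyl (2R)-2-(2,4,6-trimethoxyphenyl)piperidine-1-carboxylate | COC(=O)N1CCCC[C@@H]1c1c(OC)cc(OC)cc1OC | intermediate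
14 | (2R)-1-methyl-2-(2,4,6-trimethoxyphenyl)piperidine | CN1CCCC[C@@H]1c1c(OC)cc(OC)cc1OC | intermediate
15 | acetic anhydride | CC(=O)OC(C)=O | starting material
16 | 1-[2,4,6-trimethoxy-3-[(2R)-1-methylpiperidin-2-yl]phenyl]ethan-1-one | CN1CCCC[C@@H]1c1c(OC)cc(OC)c(C(C)=O)c1OC | intermediate
17 | 1-[2-hydroxy-4,6-dimethoxy-3-[(2R)-1-methylpiperidin-2-yl]phenyl]ethan-1-one | CN1CCCC[C@@H]1c1c(OC)cc(OC)c(C(C)=O)c1O | intermediate
18 | benzoyl chloride | O=C(Cl)c1ccccc1 | starting material
19 | 1-[2-hydroxy-4,6-dimethoxy-3-[(2R)-1-methylpiperidin-2-yl]phenyl]-3-phenylpropane-1,3-dione | CN1CCCC[C@@H]1c1c(OC)cc(OC)c(C(=O)CC(=O)c2ccccc2)c1O | intermediate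
20 | 5,7-dimethoxy-8-[(2R)-1-methylpiperidin-2-yl]-2-phenyl-4H-chromen-4-one | CN1CCCC[C@@H]1c1c(OC)cc(OC)c2c(=O)cc(-c3ccccc3)oc12 | intermediate
21 | 5,7-dihydroxy-8-[(2R)-1-methylpiperidin-2-yl]-2-phenyl-4H-chromen-4-one | CN1CCCC[C@@H]1c1c(O)cc(O)c2c(=O)cc(-c3ccccc3)oc12 | target

## Step count and least certain steps

Total step count: 8. Longest linear sequence: 8 steps (1 to 21); the route is fully linear and the other numbered starting materials enter one at a time.

**Step 3 (key step).** The most likely failures are loss of regiocontrol or of the alkene: branched hydroformylation followed by closure to the five-membered ring, or double-bond migration toward C2', which would also endanger the stereocentre. The reaction may also stall at the hemiaminal stage because the carbamate nitrogen is crowded by the di-ortho-substituted aryl group, and an N-acyliminium ion may amidoalkylate the electron-rich ring of a second molecule if traces of acid are present. Fallback, which sets out from 8 and comes back at 13: N-allylation of 8 with NaH and 3 in DMF at 0 °C gives methyl N-allyl-N-[(1R)-1-(2,4,6-trimethoxyphenyl)but-3-en-1-yl]carbamate F1. Ring-closing metathesis with the second-generation Grubbs catalyst in CH2Cl2 at 40 °C closes ring D as methyl (2R)-2-(2,4,6-trimethoxyphenyl)-3,6-dihydro-2H-pyridine-1-carboxylate F2. Hydrogenation under the conditions of step 4 gives 13. In this variant C6' comes from the allyl CH2 on nitrogen and no gas pressure is needed.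

**Step 6.** The most likely failures are erosion of configuration or ring opening through reversible heterolysis of the donor-flanked C2'–N bond under BF3 and the acetic acid formed, and demethylation at the other ortho ether, which would lead to the 6-substituted flavone series. Fallback, which sets out from 14 and comes back at 17: the ring CH between two methoxy groups is lithiated (n-BuLi, TMEDA, THF, 0 °C) and the aryllithium is acylated with N-methoxy-N-methylacetamide at −78 °C, giving 16 as an isolated compound without any acid. BCl3 in CH2Cl2 at −78 to 0 °C then cleaves the more crowded ortho ether by chelation to give 17. No compound outside the compound list is formed (F0). Acylation and ether cleavage are thereby separated, and the cold demethylation takes place on a ring already deactivated by the acetyl group.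

**Step 8.** The most likely failures are incomplete cleavage of the hindered 7-ether, and loss of configuration at C2' by ring opening toward an ortho-quinone methide once the 7-hydroxyl is free in a Lewis-acidic medium. Fallback, which sets out from 20 and comes back at 21: BCl3 in CH2Cl2 at −78 to 0 °C removes only the chelated 5-O-methyl group and gives 5-hydroxy-7-methoxy-8-[(2R)-1-methylpiperidin-2-yl]-2-phenyl-4H-chromen-4-one F3. The 7-O-methyl group is then removed by nucleophilic attack of NaSEt on the methyl carbon in DMF at 110 °C. Under these basic conditions the amine is not a leaving group, and the 7-oxygen, conjugated with the C4 carbonyl, is a good one, so 21 should form without acid.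

**Step 2.** The most likely failure is solvolytic loss of nitrogen or racemisation at C2' while the free ammonium salt sits in acidic methanol, since the benzylic cation is stabilised by three methoxy groups. Fallback, which sets out from 1, comes back at 8 and needs no N-deprotection: 1, methyl carbamate and sodium benzenesulfinate in aqueous formic acid and methanol give the α-amido sulfone methyl N-[(benzenesulfonyl)(2,4,6-trimethoxyphenyl)methyl]carbamate F4. Cs2CO3 in CH2Cl2 eliminates sulfinate to the N-acyl imine methyl N-[(E)-(2,4,6-trimethoxyphenyl)methylidene]carbamate F5. Chiral-diol-catalysed allylboration (allyldiisopropoxyborane, 3,3'-diphenyl-BINOL 15 mol%, 3 Å molecular sieves, toluene, rt), with the diol enantiomer that delivers allyl to the Re face, gives 8 directly. The enantioselectivity with a carbamate on so electron-rich and hindered an imine would have to be established, which is why the auxiliary route is preferred.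

## Further compounds

F1 | step 3 | methyl N-allyl-N-[(1R)-1-(2,4,6-trimethoxyphenyl)but-3-en-1-yl]carbamate | C=CC[C@@H](N(CC=C)C(=O)OC)c1c(OC)cc(OC)cc1OC
F2 | step 3 | methyl (2R)-2-(2,4,6-trimethoxyphenyl)-3,6-dihydro-2H-pyridine-1-carboxylate | COC(=O)N1CC=CC[C@@H]1c1c(OC)cc(OC)cc1OC
F0 | step 6 | none | none
F3 | step 8 | 5-hydroxy-7-methoxy-8-[(2R)-1-methylpiperidin-2-yl]-2-phenyl-4H-chromen-4-one | CN1CCCC[C@@H]1c1c(OC)cc(O)c2c(=O)cc(-c3ccccc3)oc12
F4 | step 2 | methyl N-[(benzenesulfonyl)(2,4,6-trimethoxyphenyl)methyl]carbamate (racemic) | COC(=O)NC(c1c(OC)cc(OC)cc1OC)S(=O)(=O)c1ccccc1
F5 | step 2 | methyl N-[(E)-(2,4,6-trimethoxyphenyl)methylidene]carbamate | COC(=O)/N=C/c1c(OC)cc(OC)cc1OC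
A1 | alternative 1 | tert-butyl (2R)-2-[2-(benzoyloxy)-4,6-dimethoxy-3-[2-(triphenylphosphoranylidene)acetyl]phenyl]piperidine-1-carboxylate | CC(C)(C)OC(=O)N1CCCC[C@@H]1c1c(OC)cc(OC)c(C(=O)C=P(c2ccccc2)(c2ccccc2)c2ccccc2)c1OC(=O)c1ccccc1
A2 | alternative 1 | tert-butyl (2R)-2-(5,7-dimethoxy-4-oxo-2-phenyl-4H-chromen-8-yl)piperidine-1-carboxylate | CC(C)(C)OC(=O)N1CCCC[C@@H]1c1c(OC)cc(OC)c2c(=O)cc(-c3ccccc3)oc12
A3 | alternative 2 | D-pipecolic acid, (2R)-piperidine-2-carboxylic acid | OC(=O)[C@H]1CCCCN1
A4 | alternative 2 | tert-butyl (2R)-2-[2-(triisopropylsilyloxy)ethynyl]piperidine-1-carboxylate | CC(C)(C)OC(=O)N1CCCC[C@@H]1C#CO[Si](C(C)C)(C(C)C)C(C)C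
A5 | alternative 2 | 3-ethoxycyclobut-2-en-1-one | CCOC1=CC(=O)C1
A6 | alternative 2 | tert-butyl (2R)-2-[4-ethoxy-2-hydroxy-6-(triisopropylsilyloxy)phenyl]piperidine-1-carboxylate | CC(C)(C)OC(=O)N1CCCC[C@@H]1c1c(O)cc(OCC)cc1O[Si](C(C)C)(C(C)C)C(C)C
A7 | alternative 3 | 1-[2-fluoro-4,6-dimethoxy-3-[(2R)-1-methylpiperidin-2-yl]phenyl]-3-phenylpropane-1,3-dione | CN1CCCC[C@@H]1c1c(OC)cc(OC)c(C(=O)CC(=O)c2ccccc2)c1F
A8 | alternative 3 | 5,7-dimethoxy-8-[(2R)-1-methylpiperidin-2-yl]-2-phenyl-4H-chromen-4-one | CN1CCCC[C@@H]1c1c(OC)cc(OC)c2c(=O)cc(-c3ccccc3)oc12
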